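**Retrosynthetic overview**
1. Target ⇐ C8 acylation with epoxy acid 3; γ-lactone closed onto C6 after reagent-controlled reduction of a C6 ketone; 2,3-epoxide from catalyst-controlled epoxidation of the central cis-alkene of an all-cis trienone.
2. Ten-membered ring ⇐ four-atom ring expansion of the cis-fused bicyclo[4.4.0] nitro ketol 20: the C6 alkoxide cleaves C6–C1 and expels nitrite from C10 (C6=O and C1=C10 formed together).
3. Bicycle 20 ⇐ p-quinol aldehyde 16 + methyl nitroacetate (nitro-aldol at C9, then Michael addition at C1).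
4. 16 ⇐ quinone monoketal 14 (from m-cresol; supplies C1–C6 and C15) + allyl bromide 12 (indium allylation, C6–C7); 12 ⇐ Baylis–Hillman chemistry on aldehyde 9.
5. Ring order: cyclohexadienone → second six-membered ring → ten-membered carbocycle → epoxide → γ-lactone.

Atom labels C1–C15 follow the germacrane numbering of the target (C6 lactone carbinol, C7 ring junction, C8 acyloxy, C9 hydroxy, C10 ester-bearing alkene carbon, C2/C3 epoxide, C4 methyl-bearing). PMB = 4-methoxybenzyl, TBS = tert-butyldimethylsilyl.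

**Step 1**
Reactants: 1 (E)-2-methylbut-2-en-1-ol
Product: 2 [(2R,3R)-2,3-dimethyloxiran-2-yl]methanol
Conditions: Ti(OiPr)4 (10 mol %), D-(−)-diisopropyl tartrate, t-BuOOH, 4 Å MS, CH2Cl2, −20 °C
Reagents that add atoms: tert-butyl hydroperoxide, CC(C)(C)OO
Why: Katsuki–Sharpless asymmetric epoxidation of an E-allylic alcohol; the D-tartrate complex delivers oxygen to the face that gives the (2R,3R)-epoxy alcohol, so both stereocentres are set by reagent control.

**Step 2**
Reactants: 2 [(2R,3R)-2,3-dimethyloxiran-2-yl]methanol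
Product: 3 (2S,3R)-2,3-dimethyloxirane-2-carboxylic acid
Conditions: TEMPO (cat.), PhI(OAc)2, MeCN/H2O 1:1, 23 °C
Reagents that add atoms: water, O
Why: TEMPO/PhI(OAc)2 oxidation of a primary alcohol to the acid via the aldehyde hydrate; the epoxide stereocentres are untouched (the C2 label changes from R to S by priority only).

**Step 3**
Reactants: 4 2,2-dimethoxyacetaldehyde; 5 vinylmagnesium bromide
Product: 6 racemic 1,1-dimethoxybut-3-en-2-ol
Conditions: THF, −78 → 0 °C; aq. NH4Cl
Reagents that add atoms: none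
Why: Grignard 1,2-addition to a non-enolisable aldehyde gives the racemic allylic alcohol (carbinol = C8, vinyl CH = C7, acetal carbon = C9).

**Step 4**
Reactants: 6 racemic 1,1-dimethoxybut-3-en-2-ol
Product: 7 (S)-1,1-dimethoxybut-3-en-2-ol
Conditions: Candida antarctica lipase B (immobilised), vinyl acetate, hexane, 30 °C, about 52% conversion
Reagents that add atoms: none
Why: Lipase-catalysed kinetic resolution (transesterification); by the Kazlauskas rule the (R)-alcohol is acetylated and (S)-7, which carries the C8 configuration of the target, is recovered.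

**Step 5**
Reactants: 7 (S)-1,1-dimethoxybut-3-en-2-ol
Product: 8 (S)-1,1-dimethoxy-2-(4-methoxybenzyloxy)but-3-ene
Conditions: NaH, 4-methoxybenzyl chloride, Bu4NI (cat.), DMF, 0 → 23 °C
Reagents that add atoms: 4-methoxybenzyl chloride, COc1ccc(CCl)cc1
Why: Williamson etherification of the alkoxide; no stereocentre is involved.

**Step 6**
Reactants: 8 (S)-1,1-dimethoxy-2-(4-methoxybenzyloxy)but-3-ene
Product: 9 (S)-3,3-dimethoxy-2-(4-methoxybenzyloxy)propanal
Conditions: OsO4 (2 mol %), NaIO4, 2,6-lutidine, dioxane/H2O 3:1, 23 °C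
Reagents that add atoms: sodium periodate, [Na+].[O-]I(=O)(=O)=O
Why: Lemieux–Johnson oxidative cleavage of the terminal alkene; lutidine buffering prevents epimerisation of the α-alkoxy aldehyde.

**Step 7**
Reactants: 9 (S)-3,3-dimethoxy-2-(4-methoxybenzyloxy)propanal; 10 isopropyl acrylate
Product: 11 isopropyl (4S)-3-hydroxy-5,5-dimethoxy-4-(4-methoxybenzyloxy)-2-methylidenepentanoate (both C3 epimers)
Conditions: DABCO (1 equiv), MeOH, 23 °C
Reagents that add atoms: none
Why: Morita–Baylis–Hillman reaction of an activated α-alkoxy aldehyde; the new carbinol centre is a mixture and is removed in step 8.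

**Step 8**
Reactants: 11 isopropyl (4S)-3-hydroxy-5,5-dimethoxy-4-(4-methoxybenzyloxy)-2-methylidenepentanoate
Product: 12 isopropyl (2Z,4S)-2-(bromomethyl)-5,5-dimethoxy-4-(4-methoxybenzyloxy)pent-2-enoate
Conditions: NBS, Me2S, CH2Cl2, 0 → 23 °C
Reagents that add atoms: N-bromosuccinimide, O=C1CCC(=O)N1Br
Why: SN2′ bromination of the Baylis–Hillman alcohol through the bromosulfonium (Corey–Kim-type) intermediate gives the favoured (Z)-2-(bromomethyl)enoate.

**Step 9**
Reactants: 13 3-methylphenol
Product: 14 4,4-dimethoxy-3-methylcyclohexa-2,5-dien-1-one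
Conditions: PhI(OAc)2 (2.1 equiv), MeOH, 0 → 23 °C
Reagents that add atoms: methanol, CO
Why: Hypervalent-iodine oxidative dearomatization of a para-unsubstituted phenol in methanol gives the p-quinone monoketal (carbonyl = C6, ketal = C3, methyl on C4).

**Step 10**
Reactants: 12 isopropyl (2Z,4S)-2-(bromomethyl)-5,5-dimethoxy-4-(4-methoxybenzyloxy)pent-2-enoate; 14 4,4-dimethoxy-3-methylcyclohexa-2,5-dien-1-one
Product: 16 p-quinol aldehyde (4-hydroxy-3-methylcyclohexa-2,5-dienone whose carbinol carbon C6 carries C7H[C(=CH2)CO2iPr]–C8H(OPMB)–C9HO; C7 and C8 as in the target; in equilibrium with its C6–O/C9 lactol), via quinol bis-acetal 15 (not isolated)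
Conditions: In powder, THF/H2O 1:1, 23 °C; then 1 M HCl, THF, 0 °C
Reagents that add atoms: water, O
Why: Barbier-type indium allylation (SE2′ γ-attack, 1,2-addition to the dienone carbonyl) forms C6–C7 and aqueous acid then unmasks the C3 ketone and C9 aldehyde; C7 is set by attack on the allyl face anti to the C9 acetal in the allylic-strain-minimised (C8–H eclipsed) conformer, while the C6 carbinol centre forms as an epimer pair, is erased in step 12, and is drawn as the epimer that cyclises through a chair in step 11.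

**Step 11**
Reactants: 16 p-quinol aldehyde; 17 methyl nitroacetate
Product: 20 cis-fused bicyclic nitro ketol TBS ether (ring fusion C1–H/C6–OH syn; C10 bears NO2 and CO2Me; C9 OTBS; C8 OPMB; C7 C(=CH2)CO2iPr; C3 ketone; C4(Me)=C5), via nitro-aldol adduct 18 (not isolated), via bicyclic nitro diol 19 (not isolated)
Conditions: MgBr2·OEt2, Et3N, CH2Cl2, −20 °C; then DBU, 0 °C; then TBSOTf, 2,6-lutidine, −40 °C
Reagents that add atoms: tert-butyldimethylsilyl trifluoromethanesulfonate, CC(C)(C)[Si](C)(C)OS(=O)(=O)C(F)(F)F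
Why: Henry (nitro-aldol) addition under Cram-chelate control (magnesium bridging C9=O and the C8 ether oxygen gives the 8,9-syn adduct, C9 S), then 6-exo intramolecular Michael addition of the nitronate to the less substituted enone carbon C1 gives the cis-fused bicycle with the ester syn to the C6 hydroxyl (hydrogen-bonded) and the nitro group anti to the C1–C6 bond, and the secondary C9 hydroxyl is silylated in preference to the tertiary one.

**Step 12**
Reactants: 20 cis-fused bicyclic nitro ketol TBS ether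
Product: 22 ten-membered dienyl triflate (C6 ketone; ring-cis C4=C5, C2=C3 and C1=C10; OTf on C3), via ten-membered ene-dione 21 (not isolated)
Conditions: KN(SiMe3)2 (2.1 equiv), THF, −78 → −40 °C; then PhNTf2, −78 °C
Reagents that add atoms: N-phenylbis(trifluoromethanesulfonimide), O=S(=O)(N(c1ccccc1)S(=O)(=O)C(F)(F)F)C(F)(F)F
Why: Proposed new method: a nitro-Grob ring expansion in which the C6 potassium alkoxide pushes electrons into the anti-periplanar C6–C1 bond while nitrite leaves from the doubly activated C10 (chair with NO2 equatorial), giving the C6 ketone and the ring-cis C1=C10 acrylate of the ten-membered ring, after which the doubly activated C2 methylene is deprotonated and O-triflated; the closest known chemistry is the Wharton–Grob fragmentation of 1,3-diol monosulfonates to cyclodecenones together with base-induced loss of nitrite from tertiary α-nitro esters, and no stereocentre is created.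

**Step 13**
Reactants: 22 ten-membered dienyl triflate
Product: 23 all-cis trienone (C6 ketone; C4=C5, C2=C3, C1=C10 all ring-cis)
Conditions: Pd(PPh3)4 (5 mol %), Bu3SnH, LiCl, THF, 23 °C
Reagents that add atoms: none
Why: Palladium-catalysed tin-hydride reduction of an enol triflate replaces OTf by H with retention of alkene geometry.

**Step 14**
Reactants: 23 all-cis trienone
Product: 24 (2S,3R)-2,3-epoxy enone
Conditions: [Mn(salen)Cl] (salen = trans-N,N′-bis(3,5-di-tert-butylsalicylidene)cyclohexane-1,2-diaminate, 5 mol %; the catalyst antipode that gives the drawn epoxide), NaOCl (aq., pH 11.3), 4-phenylpyridine N-oxide, CH2Cl2, 0 °C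
Reagents that add atoms: sodium hypochlorite, [Na+].[O-]Cl
Why: Jacobsen–Katsuki epoxidation; only the electron-rich cis-disubstituted C2=C3 bond reacts (C4=C5 is an enone, C1=C10 and C11=C13 are acrylates) and the chiral manganese–salen oxo species sets the (2S,3R) cis-epoxide by reagent control.

**Step 15**
Reactants: 24 (2S,3R)-2,3-epoxy enone
Product: 26 6,12-lactone with C8 OPMB and C9 OTBS, via C6 hydroxy ester 25 (not isolated)
Conditions: (R)-Me-CBS oxazaborolidine (20 mol %), catecholborane, toluene, −78 °C; then KOt-Bu (0.2 equiv), THF, 0 °C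
Reagents that add atoms: none
Why: Corey–Bakshi–Shibata reduction of the enone carbonyl (alkenyl as the large group; the (R)-catalyst gives the 6R carbinol) and base-catalysed 5-exo transesterification closes the trans-fused α-methylene-γ-butyrolactone.

**Step 16**
Reactants: 26 6,12-lactone with C8 OPMB and C9 OTBS
Product: 27 C8 alcohol (C9 OTBS)
Conditions: DDQ, CH2Cl2/pH 7 buffer 10:1, 0 °C
Reagents that add atoms: none
Why: Oxidative cleavage of the p-methoxybenzyl ether by DDQ; silyl ether, epoxide, lactone and esters are inert.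

**Step 17**
Reactants: 27 C8 alcohol; 3 (2S,3R)-2,3-dimethyloxirane-2-carboxylic acid
Product: 28 C9 TBS ether of the target
Conditions: 2,4,6-trichlorobenzoyl chloride, Et3N, THF; then DMAP, toluene, 23 °C
Reagents that add atoms: none
Why: Yamaguchi esterification of the hindered C8 alcohol via the mixed anhydride; no stereocentre is affected.

**Step 18**
Reactants: 28 C9 TBS ether of the target
Product: 29 target CNP0291485.6
Conditions: HF·pyridine, pyridine, THF, 0 °C
Reagents that add atoms: none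
Why: Fluoride-mediated desilylation under buffered, non-basic conditions that avoid acyl migration and epoxide opening.

**Compound list**
1 | (E)-2-methylbut-2-en-1-ol | C/C=C(\C)CO | starting material
2 | [(2R,3R)-2,3-dimethyloxiran-2-yl]methanol | OC[C@@]1(C)O[C@@H]1C | intermediate
3 | (2S,3R)-2,3-dimethyloxirane-2-carboxylic acid | OC(=O)[C@@]1(C)O[C@@H]1C | intermediate
4 | 2,2-dimethoxyacetaldehyde | COC(OC)C=O | starting material
5 | vinylmagnesium bromide | C=C[Mg]Br | starting material
6 | racemic 1,1-dimethoxybut-3-en-2-ol | COC(OC)C(O)C=C | intermediate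
7 | (S)-1,1-dimethoxybut-3-en-2-ol | COC(OC)[C@@H](O)C=C | intermediate
8 | (S)-1,1-dimethoxy-2-(4-methoxybenzyloxy)but-3-ene | COC(OC)[C@@H](OCc1ccc(OC)cc1)C=C | intermediate
9 | (S)-3,3-dimethoxy-2-(4-methoxybenzyloxy)propanal | COC(OC)[C@@H](OCc1ccc(OC)cc1)C=O | intermediate
10 | isopropyl acrylate | C=CC(=O)OC(C)C | starting material
11 | isopropyl (4S)-3-hydroxy-5,5-dimethoxy-4-(4-methoxybenzyloxy)-2-methylidenepentanoate (C3 epimers) | COC(OC)[C@@H](OCc1ccc(OC)cc1)C(O)C(=C)C(=O)OC(C)C | intermediate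
12 | isopropyl (2Z,4S)-2-(bromomethyl)-5,5-dimethoxy-4-(4-methoxybenzyloxy)pent-2-enoate | COC(OC)[C@@H](OCc1ccc(OC)cc1)/C=C(\CBr)C(=O)OC(C)C | intermediate
13 | 3-methylphenol | Cc1cccc(O)c1 | starting material
14 | 4,4-dimethoxy-3-methylcyclohexa-2,5-dien-1-one | COC1(OC)C=CC(=O)C=C1C | intermediate
15 | quinol bis-acetal (C6 carbinol on the 4,4-dimethoxy-3-methylcyclohexa-2,5-dienyl ring; C7 acrylate branch; C8 OPMB; C9 dimethyl acetal) | COC(OC)[C@@H](OCc1ccc(OC)cc1)[C@@H](C(=C)C(=O)OC(C)C)[C@@]2(O)C=C(C)C(OC)(OC)C=C2 | intermediate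
16 | p-quinol aldehyde (C3 ketone, C6 carbinol, C9 aldehyde) | O=C[C@@H](OCc1ccc(OC)cc1)[C@@H](C(=C)C(=O)OC(C)C)[C@@]2(O)C=C(C)C(=O)C=C2 | intermediate
17 | methyl nitroacetate | COC(=O)C[N+](=O)[O-] | starting material
18 | nitro-aldol adduct (C9 OH; C10 epimers) | COC(=O)C([N+](=O)[O-])[C@H](O)[C@@H](OCc1ccc(OC)cc1)[C@@H](C(=C)C(=O)OC(C)C)[C@@]2(O)C=C(C)C(=O)C=C2 | intermediate
19 | bicyclic nitro diol | COC(=O)[C@]1([N+](=O)[O-])[C@H](O)[C@@H](OCc3ccc(OC)cc3)[C@@H](C(=C)C(=O)OC(C)C)[C@@]2(O)C=C(C)C(=O)C[C@@H]12 | intermediate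
20 | cis-fused bicyclic nitro ketol TBS ether | COC(=O)[C@]1([N+](=O)[O-])[C@H](O[Si](C)(C)C(C)(C)C)[C@@H](OCc3ccc(OC)cc3)[C@@H](C(=C)C(=O)OC(C)C)[C@@]2(O)C=C(C)C(=O)C[C@@H]12 | intermediate
21 | ten-membered ene-dione (C3 and C6 ketones; cis C4=C5 and C1=C10) | O=C1/C=C(/C)C(=O)C/C=C(/C(=O)OC)[C@H](O[Si](C)(C)C(C)(C)C)[C@@H](OCc2ccc(OC)cc2)[C@H]1C(=C)C(=O)OC(C)C | intermediate
22 | ten-membered dienyl triflate | O=C1/C=C(/C)\C(OS(=O)(=O)C(F)(F)F)=C/C=C(/C(=O)OC)[C@H](O[Si](C)(C)C(C)(C)C)[C@@H](OCc2ccc(OC)cc2)[C@H]1C(=C)C(=O)OC(C)C | intermediate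
23 | all-cis trienone | O=C1/C=C(/C)\C=C/C=C(/C(=O)OC)[C@H](O[Si](C)(C)C(C)(C)C)[C@@H](OCc2ccc(OC)cc2)[C@H]1C(=C)C(=O)OC(C)C | intermediate
24 | (2S,3R)-2,3-epoxy enone | O=C1/C=C(/C)[C@H]3O[C@H]3/C=C(/C(=O)OC)[C@H](O[Si](C)(C)C(C)(C)C)[C@@H](OCc2ccc(OC)cc2)[C@H]1C(=C)C(=O)OC(C)C | intermediate
25 | C6 hydroxy ester (6R) | O[C@@H]1/C=C(/C)[C@H]3O[C@H]3/C=C(/C(=O)OC)[C@H](O[Si](C)(C)C(C)(C)C)[C@@H](OCc2ccc(OC)cc2)[C@H]1C(=C)C(=O)OC(C)C | intermediate
26 | 6,12-lactone with C8 OPMB and C9 OTBS | C=C1C(=O)O[C@@H]2/C=C(/C)[C@H]3O[C@H]3/C=C(/C(=O)OC)[C@H](O[Si](C)(C)C(C)(C)C)[C@@H](OCc4ccc(OC)cc4)[C@@H]12 | intermediate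
27 | C8 alcohol (C9 OTBS) | C=C1C(=O)O[C@@H]2/C=C(/C)[C@H]3O[C@H]3/C=C(/C(=O)OC)[C@H](O[Si](C)(C)C(C)(C)C)[C@@H](O)[C@@H]12 | intermediate
28 | C9 TBS ether of the target | C=C1C(=O)O[C@@H]2/C=C(/C)[C@H]3O[C@H]3/C=C(/C(=O)OC)[C@H](O[Si](C)(C)C(C)(C)C)[C@@H](OC(=O)[C@@]4(C)O[C@@H]4C)[C@@H]12 | intermediate
29 | CNP0291485.6 | C=C1C(=O)O[C@@H]2/C=C(/C)[C@H]3O[C@H]3/C=C(/C(=O)OC)[C@H](O)[C@@H](OC(=O)[C@@]3(C)O[C@@H]3C)[C@@H]12 | target

**Totals**
Total steps: 18. Longest linear sequence: 15 (steps 3–8, then 10–18).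

**Steps most likely to fail**

Step 12 (the new nitro-Grob ring expansion). Nitrite may be too poor a nucleofuge, or C7 may epimerise under base. Fallback with known radical chemistry, from 20 back to 22: treat 20 with PhI(OAc)2 and I2 under visible light (Suárez conditions). The C6 alkoxy radical undergoes β-scission of C6–C1, and the resulting β-nitroalkyl radical loses NO2, giving ene-dione 21, which is isolated this time. Separate treatment with KN(SiMe3)2 and PhNTf2 then gives 22. No compound outside the list is made (F0).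

Step 10 (indium allylation). Risks are 1,4-addition, poor control of C7, and loss of material if only one C6 epimer cyclises in step 11. Fallback from 11 back to 16, replacing the Barbier reaction by a catalyst-controlled allylboration: acetylate 11 (Ac2O, DMAP) to allylic acetate F1; copper-catalysed SN2′ borylation (B2pin2, CuCl, KOt-Bu, Xantphos) gives allylboronate F2; allylboration of ketone 14 with F2, catalysed by 3,3′-dibromo-BINOL of the appropriate handedness and followed by the same aqueous HCl treatment, returns to 16.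

Step 14 (Jacobsen epoxidation). Risks are the wrong face or site, and 6π-electrocyclisation of the all-cis triene 23 before it is epoxidised. Fallback from 20 back to 24, moving the epoxide to the rigid bicycle under substrate control: convert 20 (TMSOTf, Et3N; then NBS) into α-bromo ketone F3 with bromine at C2; Luche reduction (NaBH4, CeCl3·7H2O) gives bromohydrin F4; K2CO3 in MeOH closes bicyclic epoxide F5; the fragmentation conditions of step 12 (KN(SiMe3)2 only) then deliver 24 directly.

**Further compounds**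
F1 | step 10 | allylic acetate of 11 | COC(OC)[C@@H](OCc1ccc(OC)cc1)C(OC(C)=O)C(=C)C(=O)OC(C)C
F2 | step 10 | (Z)-allylboronate (pinacol ester) corresponding to 12 | COC(OC)[C@@H](OCc1ccc(OC)cc1)/C=C(\CB2OC(C)(C)C(C)(C)O2)C(=O)OC(C)C
F0 | step 12 | none | none
F3 | step 14 | C2-bromo ketone of 20 | COC(=O)[C@]1([N+](=O)[O-])[C@H](O[Si](C)(C)C(C)(C)C)[C@@H](OCc3ccc(OC)cc3)[C@@H](C(=C)C(=O)OC(C)C)[C@@]2(O)C=C(C)C(=O)[C@H](Br)[C@@H]12
F4 | step 14 | C2-bromo C3-hydroxy bicycle (bromohydrin) | COC(=O)[C@]1([N+](=O)[O-])[C@H](O[Si](C)(C)C(C)(C)C)[C@@H](OCc3ccc(OC)cc3)[C@@H](C(=C)C(=O)OC(C)C)[C@@]2(O)C=C(C)[C@@H](O)[C@H](Br)[C@@H]12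
F5 | step 14 | bicyclic 2,3-epoxide | COC(=O)[C@]1([N+](=O)[O-])[C@H](O[Si](C)(C)C(C)(C)C)[C@@H](OCc3ccc(OC)cc3)[C@@H](C(=C)C(=O)OC(C)C)[C@@]2(O)C=C(C)[C@H]4O[C@H]4[C@@H]12
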